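Ring C is cut at O1–C2 and C4–C4a into a resorcinol and a cinnamoyl unit, which are first joined the other way round, as an aryl cinnamate (the monoester of the symmetric diprenylresorcinol with silyl-protected p-coumaric acid). Light then shifts the acyl group from oxygen to carbon (photo-Fries), and a chiral thiourea base closes the freed phenol onto the enone, so that one operation isomerises the ester into the (2S)-flavanone. The step exploits ring A: C4a is its only unsubstituted carbon and lies between two oxygens, O1 and the C5 hydroxyl oxygen, that are equivalent in the resorcinol, while C6 and C8 are blocked by the prenyl groups. A removable ester group secures this substitution pattern.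

Key step: step 6

Assumption: the thiourea pseudoenantiomer, quinine- or quinidine-derived, is chosen by trial to give the 2S sense of closure.

Step 1
Reactants: 1 methyl 2,4,6-trihydroxybenzoate; 2 prenyl bromide (1-bromo-3-methylbut-2-ene, 2.2 equiv)
Product: 3 methyl 2,4,6-trihydroxy-3,5-bis(3-methylbut-2-enyl)benzoate
Conditions: 10% aq. KOH, 0 °C to rt, argon
Reagents that add atoms: none
Why: In aqueous alkali the phloroglucinol phenoxide should be alkylated mainly at carbon, and because the ester occupies the third nucleophilic ring carbon both prenyl groups can only enter at C3 and C5 (C-alkylation of a phenoxide, the ester acting as a blocking group).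

Step 2
Reactants: 3 methyl 2,4,6-trihydroxy-3,5-bis(3-methylbut-2-enyl)benzoate
Product: 4 methyl 2,6-dihydroxy-4-methoxy-3,5-bis(3-methylbut-2-enyl)benzoate
Conditions: MeI (1.05 equiv), K2CO3 (1.1 equiv), acetone, rt
Reagents that add atoms: methyl iodide, CI
Why: The 4-hydroxyl, para to the ester, is the most acidic and is not hydrogen-bonded to the ester group as the 2- and 6-hydroxyls are, so one equivalent of MeI with a weak base should etherify it alone (Williamson ether synthesis).

Step 3
Reactants: 4 methyl 2,6-dihydroxy-4-methoxy-3,5-bis(3-methylbut-2-enyl)benzoate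
Product: 6 5-methoxy-4,6-bis(3-methylbut-2-enyl)benzene-1,3-diol, via carboxylic acid 5 (not isolated)
Conditions: KOH (5 equiv), MeOH/H2O 1:1, reflux, argon; then AcOH to pH 5, 60 °C
Reagents that add atoms: none
Why: Hot aqueous alkali saponifies the ester and the electron-rich 2,6-dihydroxybenzoic acid should lose CO2 by ipso-protonation once the pH is lowered to about 5, conditions too mild to cyclise an ortho-prenylphenol (ester hydrolysis followed by protodecarboxylation).

Step 4
Reactants: 7 (E)-4-hydroxycinnamic acid (p-coumaric acid)
Product: 9 (E)-4-(tert-butyldimethylsilyloxy)cinnamic acid, via silyl ester 8 (not isolated)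
Conditions: TBSCl (2.2 equiv), imidazole, DMF, rt; then AcOH/THF/H2O, rt
Reagents that add atoms: tert-butyldimethylsilyl chloride, CC(C)(C)[Si](C)(C)Cl
Why: Silylation takes both acidic groups and the silyl ester, far more labile than the aryl silyl ether, should then be hydrolysed selectively by aqueous acetic acid (silyl ether protection).

Step 5
Reactants: 6 5-methoxy-4,6-bis(3-methylbut-2-enyl)benzene-1,3-diol (2 equiv); 9 (E)-4-(tert-butyldimethylsilyloxy)cinnamic acid
Product: 10 3-hydroxy-5-methoxy-4,6-bis(3-methylbut-2-enyl)phenyl (E)-4-(tert-butyldimethylsilyloxy)cinnamate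
Conditions: DCC, DMAP (cat.), CH2Cl2, 0 °C to rt
Reagents that add atoms: none
Why: Steglich esterification: the two hydroxyls of 6 are equivalent, so an excess of the diol (recovered and reused) should limit the reaction to monoacylation without any regiochemical question, and the neutral conditions spare the prenyl groups and the silyl ether.

Step 6
Reactants: 10 3-hydroxy-5-methoxy-4,6-bis(3-methylbut-2-enyl)phenyl (E)-4-(tert-butyldimethylsilyloxy)cinnamate
Product: 12 (2S)-2-[4-(tert-butyldimethylsilyloxy)phenyl]-5-hydroxy-7-methoxy-6,8-bis(3-methylbut-2-enyl)chroman-4-one, via chalcone 11 (not isolated)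
Conditions: hν (300 nm lamps, Pyrex), degassed toluene (5 mM), 15 °C; then in the dark, concentrated to 0.05 M, N-[3,5-bis(trifluoromethyl)phenyl]thiourea derived from 9-amino-9-deoxy-epi-quinine or 9-amino-9-deoxy-epi-quinidine (10 mol %, pseudoenantiomer giving (2S)-12), −20 °C; filtration through silica
Reagents that add atoms: none
Why: Excitation of the aryl ester cleaves the ArO–C(O) bond homolytically and the caged aryloxyl/cinnamoyl radical pair recombines at carbon; since the second ortho position and the para position of the ester oxygen both carry prenyl groups, only recombination at C4a can rearomatise, which forms C4–C4a and gives the 2',6'-dihydroxychalcone 11. The quinuclidine nitrogen of the catalyst then deprotonates one of the two equivalent ortho-hydroxyls while the thiourea binds the enone carbonyl, and the phenoxide adds to the β-carbon to form O1–C2. The closest known reactions are the photo-Fries rearrangement of aryl cinnamates to 2'-hydroxychalcones, its one-pot combination with oxa-Michael closure to chroman-4-ones, and the cinchona-thiourea-catalysed asymmetric cyclisation of 2'-hydroxychalcones to flavanones. Ring C is closed in the 6-endo-trig mode, the overall change being a formal (3+3) union of the O1–C8a–C4a unit of ring A with C2–C3–C4. The C2 stereocentre is set under catalyst control, the chiral ion pair shielding one face of the enone so that the 2S product should form, and the closure is run cold, in the dark and ended by removal of the base so that reversible ring opening cannot erode it. The step needs site selectivity in the acyl shift and in the closure, and ring A secures both: C4a is its only free carbon, and either hydroxyl gives the same flavanone.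

Step 7
Reactants: 12 (2S)-2-[4-(tert-butyldimethylsilyloxy)phenyl]-5-hydroxy-7-methoxy-6,8-bis(3-methylbut-2-enyl)chroman-4-one
Product: 13 (2S)-5-hydroxy-2-(4-hydroxyphenyl)-7-methoxy-6,8-bis(3-methylbut-2-enyl)chroman-4-one (CNP0121058.1)
Conditions: TBAF (1.1 equiv), AcOH (1.2 equiv), THF, 0 °C
Reagents that add atoms: none
Why: Fluoride cleaves the aryl silyl ether, and the acetic acid buffer protonates the phenoxide at once, so that base-induced ring opening of the flavanone, the only way to lose the C2 configuration, should not occur (fluoride desilylation).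

Compound list
1 | methyl 2,4,6-trihydroxybenzoate | COC(=O)c1c(O)cc(O)cc1O | starting material
2 | prenyl bromide (1-bromo-3-methylbut-2-ene) | CC(C)=CCBr | starting material
3 | methyl 2,4,6-trihydroxy-3,5-bis(3-methylbut-2-enyl)benzoate | COC(=O)c1c(O)c(CC=C(C)C)c(O)c(CC=C(C)C)c1O | intermediate
4 | methyl 2,6-dihydroxy-4-methoxy-3,5-bis(3-methylbut-2-enyl)benzoate | COC(=O)c1c(O)c(CC=C(C)C)c(OC)c(CC=C(C)C)c1O | intermediate
5 | 2,6-dihydroxy-4-methoxy-3,5-bis(3-methylbut-2-enyl)benzoic acid | OC(=O)c1c(O)c(CC=C(C)C)c(OC)c(CC=C(C)C)c1O | intermediate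
6 | 5-methoxy-4,6-bis(3-methylbut-2-enyl)benzene-1,3-diol | COc1c(CC=C(C)C)c(O)cc(O)c1CC=C(C)C | intermediate
7 | (E)-4-hydroxycinnamic acid (p-coumaric acid) | OC(=O)/C=C/c1ccc(O)cc1 | starting material
8 | tert-butyldimethylsilyl (E)-4-(tert-butyldimethylsilyloxy)cinnamate | CC(C)(C)[Si](C)(C)OC(=O)/C=C/c1ccc(O[Si](C)(C)C(C)(C)C)cc1 | intermediate
9 | (E)-4-(tert-butyldimethylsilyloxy)cinnamic acid | OC(=O)/C=C/c1ccc(O[Si](C)(C)C(C)(C)C)cc1 | intermediate
10 | 3-hydroxy-5-methoxy-4,6-bis(3-methylbut-2-enyl)phenyl (E)-4-(tert-butyldimethylsilyloxy)cinnamate | COc1c(CC=C(C)C)c(O)cc(OC(=O)/C=C/c2ccc(O[Si](C)(C)C(C)(C)C)cc2)c1CC=C(C)C | intermediate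
11 | (E)-3-[4-(tert-butyldimethylsilyloxy)phenyl]-1-[2,6-dihydroxy-4-methoxy-3,5-bis(3-methylbut-2-enyl)phenyl]prop-2-en-1-one | COc1c(CC=C(C)C)c(O)c(C(=O)/C=C/c2ccc(O[Si](C)(C)C(C)(C)C)cc2)c(O)c1CC=C(C)C | intermediate
12 | (2S)-2-[4-(tert-butyldimethylsilyloxy)phenyl]-5-hydroxy-7-methoxy-6,8-bis(3-methylbut-2-enyl)chroman-4-one | COc1c(CC=C(C)C)c(O)c2c(c1CC=C(C)C)O[C@H](c1ccc(O[Si](C)(C)C(C)(C)C)cc1)CC2=O | intermediate
13 | (2S)-5-hydroxy-2-(4-hydroxyphenyl)-7-methoxy-6,8-bis(3-methylbut-2-enyl)chroman-4-one | COc1c(CC=C(C)C)c(O)c2c(c1CC=C(C)C)O[C@H](c1ccc(O)cc1)CC2=O | target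

Total step count: 7
Longest linear sequence: 6 steps (steps 1, 2, 3, 5, 6, 7; step 4 is the side branch)

Steps most likely to fail

Step 6. The facial selectivity of the ring closure may be poor, because chalcone 11 can close without the catalyst (thermally or under the lamp) and because the closure is reversible on a basic catalyst. The fallback is a kinetic resolution that sets out from compound 12 of insufficient enantiomeric purity and comes back to compound 12. Acetylation of the chelated 5-hydroxyl (Ac2O, pyridine, DMAP, CH2Cl2) gives (2S)-2-[4-(tert-butyldimethylsilyloxy)phenyl]-7-methoxy-6,8-bis(3-methylbut-2-enyl)-4-oxochroman-5-yl acetate F1, still mixed with its 2R enantiomer. Asymmetric transfer hydrogenation with RuCl(p-cymene)[(R,R)-TsDPEN] in HCO2H/Et3N and ethyl acetate should reduce only the 2R ketone, from the face opposite the 2-aryl group, to (2R,4R)-2-[4-(tert-butyldimethylsilyloxy)phenyl]-4-hydroxy-7-methoxy-6,8-bis(3-methylbut-2-enyl)chroman-5-yl acetate F2, which is removed by chromatography. NH3 in MeOH at 0 °C then frees the 5-hydroxyl of the unreacted 2S ketone F1 and returns 12.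

Step 1. The twofold C-alkylation may stall at the monoprenyl stage or run on to O-alkylation and to geminal dialkylation with loss of aromaticity. The fallback replaces phenoxide alkylation by halogenation and cross-coupling; it sets out from compound 1 and comes back at compound 3. Iodination (I2, NaHCO3, THF/H2O, 0 °C) should give methyl 2,4,6-trihydroxy-3,5-diiodobenzoate F3. A twofold Stille coupling with tributyl(3-methylbut-2-enyl)stannane (Pd(PPh3)4, DMF, 80 °C) then places each prenyl group exactly where an iodine stood, giving 3.

Step 2. The site selectivity of the O-methylation may be lost, since the 4-hydroxyl is flanked by two prenyl groups, and a chelated 2- or 6-hydroxyl or more than one hydroxyl may react. The fallback reverses the order of the two operations; it sets out from compound 1 and comes back at compound 4. Compound 1 is methylated first (MeI, K2CO3, acetone, rt), where the 4-hydroxyl is unhindered, to methyl 2,6-dihydroxy-4-methoxybenzoate F4. F4 is then C-prenylated twice with 2 (10% aq. KOH, 0 °C), C3 and C5 being its only free ring positions, to give 4.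

Further compounds
F1 | step 6 | (2S)-2-[4-(tert-butyldimethylsilyloxy)phenyl]-7-methoxy-6,8-bis(3-methylbut-2-enyl)-4-oxochroman-5-yl acetate | COc1c(CC=C(C)C)c(OC(C)=O)c2c(c1CC=C(C)C)O[C@H](c1ccc(O[Si](C)(C)C(C)(C)C)cc1)CC2=O
F2 | step 6 | (2R,4R)-2-[4-(tert-butyldimethylsilyloxy)phenyl]-4-hydroxy-7-methoxy-6,8-bis(3-methylbut-2-enyl)chroman-5-yl acetate | COc1c(CC=C(C)C)c(OC(C)=O)c2c(c1CC=C(C)C)O[C@@H](c1ccc(O[Si](C)(C)C(C)(C)C)cc1)C[C@H]2O
F3 | step 1 | methyl 2,4,6-trihydroxy-3,5-diiodobenzoate | COC(=O)c1c(O)c(I)c(O)c(I)c1O
F4 | step 2 | methyl 2,6-dihydroxy-4-methoxybenzoate | COC(=O)c1c(O)cc(OC)cc1O
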